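**Route in brief**

- Retrosynthesis: the C18 acetate is removed first. The C13–C16 and C14–C15 bonds are cut next (methyl and carboxyl taken off a C13≡C14 alkyne), then the C8–C17 bond (methyl taken off a C8 ketone). Last, the open chain is rejoined on paper between C8 and C14.
- Enabling feature: C8 (the tertiary carbinol carbon of ring B) and C14 (the carbon α to the carboxyl) are not bonded in the target, yet C8, C9, C11, C12, C13 and C14 are the six atoms of ring C of an abietane. Neoabietic acid supplies that ring together with rings A and B, the 4R carbon carrying the oxidised C18, the C4 and C10 methyls and the C5, C9 and C10 configurations.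
- Forward: no ring is formed. Rings A and B are bought; ring C is trimmed to a 13-oxo-8(14)-ene, epoxidised and opened between C8 and C14 by an Eschenmoser–Tanabe fragmentation. C17 is then joined to C8, C16 and C15 are added across the alkyne, and O18 is acetylated.
- Stereochemistry: C4, C5, C9 and C10 are those of neoabietic acid. C8 comes from α-face epoxidation of the 8(17)-methylene (away from the axial C10 methyl) followed by hydride opening at C17. The 13E alkene comes from syn carboalumination and carboxylation with retention.

Key step: step 4

Remark: the oxirane of 4 is drawn 8α,14α (hydroperoxide adding to C8 on the face opposite the C10 methyl); this is an assumption without consequence, because C8 and C14 both lose their configuration in step 4.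

**Step 1**
Reactants: 1 neoabietic acid
Product: 2 methyl neoabietate
Conditions: MeI, K2CO3, DMF, rt
Reagents that add atoms: iodomethane, CI
Why: SN2 O-alkylation of the potassium carboxylate (ester formation under basic conditions) is chosen because acid would isomerise the 8(14),13(15)-diene; no stereocentre is touched.

**Step 2**
Reactants: 2 methyl neoabietate
Product: 3 methyl 13-oxopodocarp-8(14)-en-18-oate
Conditions: O3 (1 equiv), CH2Cl2–MeOH, −78 °C; then Me2S, −78 °C → rt
Reagents that add atoms: ozone, [O-][O+]=O
Why: Chemoselective ozonolysis should cleave the electron-rich tetrasubstituted exocyclic C13=C15 bond well before the trisubstituted C8=C14 bond, which becomes a deactivated enone as soon as the first cleavage has occurred, while the isopropylidene carbon leaves as acetone.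

**Step 3**
Reactants: 3 methyl 13-oxopodocarp-8(14)-en-18-oate
Product: 4 methyl 8α,14α-epoxy-13-oxopodocarpan-18-oate
Conditions: 30% aq. H2O2, aq. NaOH (cat.), MeOH, 0 °C → rt
Reagents that add atoms: hydrogen peroxide, OO
Why: Weitz–Scheffer nucleophilic epoxidation: hydroperoxide should add in conjugate fashion to C8 from the α face (opposite the C10 methyl) and the enolate should close the oxirane on the same face, while the hindered tertiary C18 ester resists saponification at this temperature; the two new centres are temporary.

**Step 4**
Reactants: 4 methyl 8α,14α-epoxy-13-oxopodocarpan-18-oate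
Product: 6 methyl 8-oxo-15,16,17-trinorlabd-13-yn-18-oate, via tosylhydrazone 5 (not isolated)
Conditions: TsNHNH2 (1.05 equiv), AcOH–CH2Cl2 (1:1), −20 °C → rt
Reagents that add atoms: none
Why: Condensation of TsNHNH2 with the unhindered C13 ketone gives tosylhydrazone 5; loss of the N–H proton opens the oxirane at C14 to an 8-oxygenated 13-(tosylazo)-13-ene, and the C8 oxygen then expels the C8–C14 sigma bond anti to the departing nitrogen, so that the C8 carbonyl and the C13≡C14 triple bond form while N2 and p-toluenesulfinate leave. This is the Eschenmoser–Tanabe fragmentation of α,β-epoxy ketone sulfonylhydrazones, precedented for cyclic epoxy ketones with hydrogen on the α carbon and a fully substituted β carbon, which give terminal alkynyl ketones. No ring is closed; ring C is opened between C8 and C14 and rings A and B are untouched. No stereocentre is created: C8 becomes trigonal and C14 digonal, so either oxirane epimer would give the same product, and C9 next to the new ketone already carries its but-3-ynyl chain equatorially and has no drive to epimerise. The only selectivity needed is which C–C bond breaks, and the mechanism allows only the bond between the α carbon (C14) and the β carbon (C8) of the epoxy ketone. The C18 methyl ester is inert to the acetic acid medium, and only a slight excess of the hydrazide is used so that the product ketone is not itself converted to a hydrazone.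

**Step 5**
Reactants: 6 methyl 8-oxo-15,16,17-trinorlabd-13-yn-18-oate; 7 methyltriphenylphosphonium bromide
Product: 8 methyl 15,16-dinorlabd-8(17)-en-13-yn-18-oate
Conditions: 7, NaN(SiMe3)2, THF, 0 °C; then 6, 0 → 50 °C
Reagents that add atoms: methyltriphenylphosphonium bromide (7), [Br-].C[P+](c1ccccc1)(c1ccccc1)c1ccccc1
Why: Wittig methylenation with the non-stabilised ylide should convert the C8 ketone into the exocyclic alkene (C17); the ylide is too weak a base to deprotonate the terminal alkyne, the hindered ester is untouched and C9 stays in its stable equatorial configuration.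

**Step 6**
Reactants: 8 methyl 15,16-dinorlabd-8(17)-en-13-yn-18-oate
Product: 9 methyl 8α,17-epoxy-15,16-dinorlabd-13-yn-18-oate
Conditions: mCPBA, CH2Cl2, 0 °C
Reagents that add atoms: 3-chloroperbenzoic acid, OOC(=O)c1cccc(Cl)c1
Why: Prilezhaev epoxidation: the peracid should approach the 1,1-disubstituted alkene from the α face because the β face is screened by the axial C10 methyl (1,3-diaxial to the incoming oxygen), which sets the C8–O bond α (equatorial) and C17 β; the terminal alkyne is much less nucleophilic and should not react.

**Step 7**
Reactants: 9 methyl 8α,17-epoxy-15,16-dinorlabd-13-yn-18-oate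
Product: 10 15,16-dinorlabd-13-yne-8α,18-diol
Conditions: LiAlH4, THF, 0 °C → reflux; Fieser work-up (H2O, aq. NaOH)
Reagents that add atoms: none
Why: Hydride reduction: LiAlH4 should open the oxirane by SN2 attack at the primary C17, so the C8–O bond and the 8α configuration are kept and C17 becomes the axial methyl, and it reduces the C18 ester to the primary alcohol; the isolated alkyne is inert.

**Step 8**
Reactants: 10 15,16-dinorlabd-13-yne-8α,18-diol; 11 trimethylaluminium; 12 carbon dioxide
Product: 15 8α,18-dihydroxylabd-13E-en-15-oic acid, via alkenylalane 13 (not isolated), via lithium alanate 14 (not isolated)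
Conditions: Me3Al (5 equiv), Cp2ZrCl2 (25 mol %), CH2Cl2, 0 °C → rt; volatiles removed; n-BuLi, THF, −78 → 0 °C; CO2, −78 °C → rt; 1 M HCl, 0 °C
Reagents that add atoms: trimethylaluminium (11), C[Al](C)C; carbon dioxide (12), O=C=O
Why: Negishi zirconium-catalysed carboalumination should add methyl (to C13) and aluminium (to the terminal C14) syn across the alkyne, the two hydroxyls being masked in the flask as aluminium alkoxides; conversion to the alanate with n-BuLi makes the alkenyl–aluminium bond nucleophilic enough to add to CO2 with retention, which fixes the 13E geometry.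

**Step 9**
Reactants: 15 8α,18-dihydroxylabd-13E-en-15-oic acid
Product: 17 18-acetoxy-8α-hydroxylabd-13E-en-15-oic acid, via mixed anhydride 16 (not isolated)
Conditions: Ac2O, pyridine, rt; then H2O–THF, rt
Reagents that add atoms: acetic anhydride, CC(=O)OC(C)=O
Why: Chemoselective O-acetylation: without an acyl-transfer catalyst only the primary C18 hydroxyl should be acylated, the tertiary 8α hydroxyl being inert under these conditions, and the carboxyl that is tied up in the flask as the mixed acetic anhydride is released by water, which attacks the more electrophilic acetyl carbonyl.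

**Compound list**

1 | neoabietic acid, abieta-8(14),13(15)-dien-18-oic acid (5α-H, 9α-H, 10β-methyl, carboxyl α on C4) | OC(=O)[C@]1(C)CCC[C@]2(C)[C@H]3CCC(=C(C)C)C=C3CC[C@@H]12 | starting material
2 | methyl neoabietate, methyl abieta-8(14),13(15)-dien-18-oate | COC(=O)[C@]1(C)CCC[C@]2(C)[C@H]3CCC(=C(C)C)C=C3CC[C@@H]12 | intermediate
3 | methyl 13-oxopodocarp-8(14)-en-18-oate | COC(=O)[C@]1(C)CCC[C@]2(C)[C@H]3CCC(=O)C=C3CC[C@@H]12 | intermediate
4 | methyl 8α,14α-epoxy-13-oxopodocarpan-18-oate (oxirane oxygen on the α face, rings B and C cis) | COC(=O)[C@]1(C)CCC[C@]2(C)[C@H]3CCC(=O)[C@@H]4O[C@@]43CC[C@@H]12 | intermediate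
5 | C13 p-toluenesulfonylhydrazone of 4 (drawn E about C=N; either geometry fragments) | COC(=O)[C@]1(C)CCC[C@]2(C)[C@H]3CC/C(=N\NS(=O)(=O)c5ccc(C)cc5)[C@@H]4O[C@@]43CC[C@@H]12 | intermediate (not isolated)
6 | methyl 8-oxo-15,16,17-trinorlabd-13-yn-18-oate (but-3-ynyl chain β, equatorial on C9) | COC(=O)[C@]1(C)CCC[C@]2(C)[C@@H](CCC#C)C(=O)CC[C@@H]12 | intermediate
7 | methyltriphenylphosphonium bromide | [Br-].C[P+](c1ccccc1)(c1ccccc1)c1ccccc1 | starting material
8 | methyl 15,16-dinorlabd-8(17)-en-13-yn-18-oate | COC(=O)[C@]1(C)CCC[C@]2(C)[C@@H](CCC#C)C(=C)CC[C@@H]12 | intermediate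
9 | methyl 8α,17-epoxy-15,16-dinorlabd-13-yn-18-oate (spiro oxirane, oxygen α, CH2 β) | COC(=O)[C@]1(C)CCC[C@]2(C)[C@@H](CCC#C)[C@@]3(CO3)CC[C@@H]12 | intermediate
10 | 15,16-dinorlabd-13-yne-8α,18-diol (8α-OH equatorial, 8β-methyl axial) | OC[C@]1(C)CCC[C@]2(C)[C@@H](CCC#C)[C@](C)(O)CC[C@@H]12 | intermediate
11 | trimethylaluminium | C[Al](C)C | starting material
12 | carbon dioxide | O=C=O | starting material
13 | (13E)-14-(dimethylalumino)-15-norlabd-13-ene-8α,18-diyl bis(dimethylaluminium alkoxide) | C[Al](C)OC[C@]1(C)CCC[C@]2(C)[C@@H](CC/C(C)=C/[Al](C)C)[C@](C)(O[Al](C)C)CC[C@@H]12 | intermediate (not isolated)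
14 | trilithium tris(butyl) ate complex of 13 (butyl on each aluminium) | [Li+].[Li+].[Li+].CCCC[Al-](C)(C)OC[C@]1(C)CCC[C@]2(C)[C@@H](CC/C(C)=C/[Al-](C)(C)CCCC)[C@](C)(O[Al-](C)(C)CCCC)CC[C@@H]12 | intermediate (not isolated)
15 | 8α,18-dihydroxylabd-13E-en-15-oic acid | OC[C@]1(C)CCC[C@]2(C)[C@@H](CC/C(C)=C/C(=O)O)[C@](C)(O)CC[C@@H]12 | intermediate
16 | acetic 18-acetoxy-8α-hydroxylabd-13E-en-15-oic anhydride | CC(=O)OC[C@]1(C)CCC[C@]2(C)[C@@H](CC/C(C)=C/C(=O)OC(C)=O)[C@](C)(O)CC[C@@H]12 | intermediate (not isolated)
17 | 18-acetoxy-8α-hydroxylabd-13E-en-15-oic acid | CC(=O)OC[C@]1(C)CCC[C@]2(C)[C@@H](CC/C(C)=C/C(=O)O)[C@](C)(O)CC[C@@H]12 | target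

**Count**

Total: 9 steps. Longest linear sequence: 9 steps, from neoabietic acid 1 to 17.

**Steps most likely to fail**

Step 8. The carbometalation may stop short, or the alanate may fail to transfer its alkenyl group to CO2 in the presence of the two aluminium alkoxides, so that protonolysis on work-up returns the uncarboxylated 13-methyl alkene. The fallback sets out from diol 10 and separates the two events. The same carboalumination would be quenched with I2 (THF, −30 °C) to give (13E)-14-iodo-15-norlabd-13-ene-8α,18-diol F1. Palladium-catalysed hydroxycarbonylation of this alkenyl iodide (Pd(OAc)2, PPh3, CO 1 atm, K2CO3, DMF–H2O, 60 °C) should then install the carboxyl with retention of the alkene geometry, and the route is rejoined at acid 15.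

Step 6. Facial selectivity may be poor, the peracid also attacking the β face and giving the 8-epi oxirane and hence the 8β-alcohol. The fallback sets out from alkene 8 and uses a bulkier oxidant with a different way to the methyl group. Dihydroxylation (OsO4 cat., N-methylmorpholine N-oxide, acetone–H2O) should give methyl 8α,17-dihydroxy-15,16-dinorlabd-13-yn-18-oate F2, whose diastereomer, if formed, is more easily separated than the oxiranes. Selective sulfonylation of the primary hydroxyl (TsCl, pyridine, 0 °C) would give methyl 8α-hydroxy-17-(p-toluenesulfonyloxy)-15,16-dinorlabd-13-yn-18-oate F3. LiAlH4 in THF should then remove the sulfonate by hydride (through the oxirane closed in the flask) and reduce the ester, so that the route is rejoined at diol 10, passing over 9.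

Step 4. The sulfonylhydrazone may open the oxirane but not fragment cleanly, the hydroxy azoalkene being diverted by addition of acetic acid or by tautomerisation, or the product ketone may be consumed by the reagent. The fallback sets out from enone 3 and makes the same C8–C14 cut oxidatively. Ozonolysis of the enone double bond with alkaline H2O2 work-up (O3, CH2Cl2–MeOH, −78 °C; then aq. H2O2, NaOH) should excise C14 and give 18-methyl hydrogen 8-oxo-14,15,16,17-tetranorlabdane-13,18-dioate F4. Coupling with N-hydroxyphthalimide (N,N'-diisopropylcarbodiimide, CH2Cl2) would give methyl 13-(1,3-dioxoisoindolin-2-yloxy)-8,13-dioxo-14,15,16,17-tetranorlabdan-18-oate F5. Nickel-catalysed decarboxylative alkynylation with ethynylzinc chloride (NiCl2·6H2O, 2,2'-bipyridine, THF–DMF, rt) should replace the activated carboxyl by an ethynyl group, which gives the but-3-ynyl ketone, and the route is rejoined at alkynone 6.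

**Further compounds**

F1 | step 8 | (13E)-14-iodo-15-norlabd-13-ene-8α,18-diol | OC[C@]1(C)CCC[C@]2(C)[C@@H](CC/C(C)=C/I)[C@](C)(O)CC[C@@H]12
F2 | step 6 | methyl 8α,17-dihydroxy-15,16-dinorlabd-13-yn-18-oate | COC(=O)[C@]1(C)CCC[C@]2(C)[C@@H](CCC#C)[C@](CO)(O)CC[C@@H]12
F3 | step 6 | methyl 8α-hydroxy-17-(p-toluenesulfonyloxy)-15,16-dinorlabd-13-yn-18-oate | COC(=O)[C@]1(C)CCC[C@]2(C)[C@@H](CCC#C)[C@](COS(=O)(=O)c3ccc(C)cc3)(O)CC[C@@H]12
F4 | step 4 | 18-methyl hydrogen 8-oxo-14,15,16,17-tetranorlabdane-13,18-dioate | COC(=O)[C@]1(C)CCC[C@]2(C)[C@@H](CCC(=O)O)C(=O)CC[C@@H]12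
F5 | step 4 | methyl 13-(1,3-dioxoisoindolin-2-yloxy)-8,13-dioxo-14,15,16,17-tetranorlabdan-18-oate | COC(=O)[C@]1(C)CCC[C@]2(C)[C@@H](CCC(=O)ON3C(=O)c4ccccc4C3=O)C(=O)CC[C@@H]12
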